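The numbers in the tables come from a simulation with constants of no real substance.

No closed flask can hold more than its charge, yet once I count the 2.00% of quenched substrate that the protic impurity can take, one for one, Friday's row at 60.0 s adds up to 105% and the row at 80.0 s to 95.0%.

| setting | Friday's | flask |
|---|---|---|
| starting material | 2 mM | 2.0 mM |
| protic impurity | 0.040 mM | 0.0400 mM |
| remark | the very flask that is asked about, followed so far |  |
| time |  | 15 min |

Friday's run (percent of the starting material charged)

| time / s | starting material / % | target / % | isomer of the product / % | side product / % |
|---|---|---|---|---|
| 15.0 | 0 | 48 | 25 | 22 |
| 30.0 | 0 | 32 | 45 | 24 |
| 40.0 | 0 | 23 | 53 | 23 |
| 60.0 | 0 | 17 | 62 | 24 |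
| 80.0 | 0 | 9 | 61 | 23 |

(readings scatter by 1.5 percentage points)

- a species is counted by the starting material in it: one side product counts as two
- the numbers in the tables scatter by 1.5 percentage points (one standard deviation)
- steps that have been proposed: starting material -> target; target <-> isomer of the product; starting material + target -> side product; starting material + protic impurity -> quenched substrate
- the reaction counts as stopped when no species that holds the starting material changes by six tenths of a point or more over the second half of the time

1. which holds at 15 min: what has brought the reaction to rest, or that it has not come to rest (forward and back rates have come level / all of the starting material has reacted / it is still moving)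
2. conversion of starting material at 15 min
3. amount of target at 15 min, in percent of the starting material charged
4. amount of isomer of the product at 15 min, in percent of the starting material charged
5. amount of side product at 15 min, in percent of the starting material charged

I want K, the rate constant of target to isomer divided by that of isomer to target. Where the forward and back rates run level, each constant times its own species gives the same rate, so time drops out and K reads as isomer over target, the equilibrium constant. The direct way divides the last row's isomer by its target and gives 6.78.

The second way leaves the target peak out. Starting material reads 0% from 15.0 s on and side product reads flat, with a mean of 23.2%, so target plus isomer must make 74.8%. Isomer reads 62% and 61% at the last two times, a mean of 61.5%, which leaves target 13.3% by difference and K = 4.62.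

The two ways part, and I distrust the direct one: it leans on the row that sums to 95.0%, and a scatter of 1.5 percentage points weighs more on a target reading of 9% than on an isomer reading of 61%. So I carry 4.62, isomer over target at level. The readings end at 80.0 s, far short of 15 min, and for that time I commit to starting material reacted to the end, target 13.3%, isomer 61.5% and side product 23.2%.

The forecast says forward and back rates have come level, conversion 100%, target 8%, isomer 67% and side product 23.3%, and adds: "The floor is the uncertain part."

The flask gives all of the starting material has reacted, conversion 100%, target 12.2%, isomer 62.5% and side product 23.2%.

    starting material → target, rate k1*[starting material]/(1 + ([starting material]/sat1)) (0.163 mM, k = 2.07 s⁻¹)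
    target ⇌ isomer of the product (K = 5.11, k = 0.0395 s⁻¹)
    starting material + target → side product (k = 78.1 M⁻¹ s⁻¹)
    starting material + protic impurity → quenched substrate (k = 2410 M⁻¹ s⁻¹)

In the neighbour flask, charged with 3.4 mM of starting material, the same reckoning takes side product 41.4% and quenched substrate 1.18% off the charge, which leaves 57.5% for target and isomer. Dividing by one plus K gives target 10.2%, and that neighbour flask holds 9.40%. Its isomer over target stands at 5.11, and in the flask at 5.12.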